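**Retrosynthetic overview**
1. Last come the C9 acetate and the C8 epoxyangelate; the latter is put on by Mitsunobu inversion of an 8-epi alcohol with a separately made (2S,3S)-epoxy acid.
2. Key disconnection C7–C8: a butenolide-derived allylchromium (a lactone homoenolate, with the enoate β-carbon C7 as nucleophile) adds to the C8 aldehyde, closes the ten-membered ring and unveils the α-methylene lactone; this replaces the customary C6–C7 allylation–lactonisation.
3. The seco-aldehyde comes from ring-closing metathesis of a C6 2-(bromomethyl)acrylate (butenolide) and from aldol–elimination of an L-malate-derived ester (C8–C10, C14) onto a cis-epoxy aldehyde (C1=C10).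
4. The cis-epoxy aldehyde comes from Sharpless epoxidation of a (2Z,4Z)-dienol, itself from Stille coupling of a Z-iodoalkene; C6 is set by asymmetric propynylation of acrolein.
5. Ring order: C2–C3 oxirane, then butenolide, then ten-membered carbocycle; the side-chain oxirane is made in a separate branch.

Assumption: locants C1–C15 in names and comments are germacrane numbers (C12 = lactone carbonyl on O–C6, C13 = exocyclic CH2, C14 = ester carbon, C15 = methyl), and all numbered starting materials are taken as catalogue chemicals.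

**Route**

Step 1
Reactants: 1 dimethyl (2S)-2-hydroxybutanedioate
Product: 2 methyl (3S)-3,4-dihydroxybutanoate
Conditions: BH3·SMe2, NaBH4 (5 mol%), THF, 0 °C → rt; MeOH
Reagents that add atoms: none
Why: Hydroxyl-directed borane reduction (Saito–Moriwake) delivers hydride only to the ester next to the free hydroxyl, so the remote ester and the L-malate stereocentre (future C9, S) are carried over unchanged.

Step 2
Reactants: 2 methyl (3S)-3,4-dihydroxybutanoate
Product: 3 methyl (3S)-3,4-bis(triethylsilyloxy)butanoate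
Conditions: Et3SiCl, imidazole, DMF, 0 °C → rt
Reagents that add atoms: chlorotriethylsilane (CC[Si](CC)(CC)Cl)
Why: Standard silylation of both hydroxyls gives an ester whose lithium enolate resists β-elimination at −78 °C and whose primary silyl ether can later be oxidised selectively.

Step 3
Reactants: 4 (2Z)-2-methylbut-2-enoic acid
Product: 5 (2Z)-2-methylbut-2-en-1-ol
Conditions: LiAlH4, Et2O, 0 °C
Reagents that add atoms: none
Why: LiAlH4 reduces the carboxylic acid 1,2-selectively to the allylic alcohol and leaves the trisubstituted Z double bond intact.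

Step 4
Reactants: 5 (2Z)-2-methylbut-2-en-1-ol
Product: 6 [(2R,3S)-2,3-dimethyloxiran-2-yl]methanol
Conditions: Ti(OiPr)4 (10 mol%), D-(−)-diethyl tartrate (12 mol%), tBuOOH, 4 Å MS, CH2Cl2, −20 °C
Reagents that add atoms: tert-butyl hydroperoxide (CC(C)(C)OO)
Why: In this Sharpless asymmetric epoxidation the complex of Ti(OiPr)4, D-(−)-tartrate and tBuOOH delivers oxygen to the face that gives the (2R,3S)-epoxy alcohol, and the Z geometry fixes the cis relation of CH2OH and the C3 methyl.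

Step 5
Reactants: 6 [(2R,3S)-2,3-dimethyloxiran-2-yl]methanol
Product: 7 (2S,3S)-2,3-dimethyloxirane-2-carboxylic acid
Conditions: RuCl3·xH2O (2 mol%), NaIO4, MeCN/EtOAc/H2O, rt
Reagents that add atoms: water (O), sodium periodate ([Na+].[O-]I(=O)(=O)=O)
Why: The RuCl3/NaIO4 oxidation takes the primary alcohol to the acid through the aldehyde hydrate without opening the trisubstituted epoxide, and both stereocentres are untouched (the C2 descriptor changes from R to S by priority only).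

Step 6
Reactants: 8 prop-2-enal, 9 propyne
Product: 10 (3S)-hex-1-en-4-yn-3-ol
Conditions: Me2Zn, ProPhenol ligand (the antipode that gives the 3S alcohol, 10 mol%), Ph3P=O (20 mol%), toluene, 0 °C
Reagents that add atoms: none
Why: In this Trost asymmetric alkynylation the chiral catalyst formed from Me2Zn and the ProPhenol ligand delivers methylzinc propynylide to one face of acrolein and so sets C6 (3S here).

Step 7
Reactants: 10 (3S)-hex-1-en-4-yn-3-ol
Product: 12 (3S,4Z)-5-iodohexa-1,4-dien-3-ol, via sodium alanate Na[Al(C6H8O)(OCH2CH2OCH3)2] 11 (not isolated)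
Conditions: NaAlH2(OCH2CH2OCH3)2, THF, 0 °C → rt; then I2, −78 → 0 °C
Reagents that add atoms: diiodine (II)
Why: Alkoxide-directed trans-hydroalumination of the propargylic alcohol places aluminium on C4 in a five-membered oxa-aluminacycle, and iodinolysis with retention gives the Z-iodoalkene that fixes the later ring-cis C4=C5 geometry.

Step 8
Reactants: 12 (3S,4Z)-5-iodohexa-1,4-dien-3-ol
Product: 13 1-({[(3S,4Z)-5-iodohexa-1,4-dien-3-yl]oxy}methyl)-4-methoxybenzene
Conditions: NaH, 4-MeOC6H4CH2Cl, Bu4NI (cat.), THF/DMF, 0 °C → rt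
Reagents that add atoms: 4-methoxybenzyl chloride (COc1ccc(CCl)cc1)
Why: Williamson etherification masks the bis-allylic C6 hydroxyl, which would otherwise be epoxidised in step 10 and interfere with the enolate chemistry of step 12.

Step 9
Reactants: 13 1-({[(3S,4Z)-5-iodohexa-1,4-dien-3-yl]oxy}methyl)-4-methoxybenzene, 14 (2Z)-3-(tributylstannyl)prop-2-en-1-ol
Product: 15 (2Z,4Z,6S)-6-[(4-methoxyphenyl)methoxy]-4-methylocta-2,4,7-trien-1-ol
Conditions: PdCl2(MeCN)2 (5 mol%), DMF, rt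
Reagents that add atoms: none
Why: Stille cross-coupling proceeds with retention at both sp2 carbons and gives the (2Z,4Z)-dienol.

Step 10
Reactants: 15 (2Z,4Z,6S)-6-[(4-methoxyphenyl)methoxy]-4-methylocta-2,4,7-trien-1-ol
Product: 16 {(2R,3S)-3-[(2Z,4S)-4-[(4-methoxyphenyl)methoxy]hexa-2,5-dien-2-yl]oxiran-2-yl}methanol
Conditions: Ti(OiPr)4 (20 mol%), D-(−)-diethyl tartrate (24 mol%), tBuOOH, 4 Å MS, CH2Cl2, −20 °C
Reagents that add atoms: tert-butyl hydroperoxide (CC(C)(C)OO)
Why: Sharpless asymmetric epoxidation touches only the allylic-alcohol double bond, D-(−)-tartrate sets C2 (R) and C3 (S), the Z-alkene gives the cis-epoxide, and the minor diastereomer expected from this slow Z-substrate class is removed by chromatography.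

Step 11
Reactants: 16 {(2R,3S)-3-[(2Z,4S)-4-[(4-methoxyphenyl)methoxy]hexa-2,5-dien-2-yl]oxiran-2-yl}methanol
Product: 17 (2S,3S)-3-[(2Z,4S)-4-[(4-methoxyphenyl)methoxy]hexa-2,5-dien-2-yl]oxirane-2-carbaldehyde
Conditions: Dess–Martin periodinane, pyridine, CH2Cl2, 0 °C
Reagents that add atoms: none
Why: Pyridine-buffered Dess–Martin oxidation gives the cis-epoxy aldehyde without epimerising its α-carbon (the C2 descriptor changes to S by priority only).

Step 12
Reactants: 3 methyl (3S)-3,4-bis(triethylsilyloxy)butanoate, 17 (2S,3S)-3-[(2Z,4S)-4-[(4-methoxyphenyl)methoxy]hexa-2,5-dien-2-yl]oxirane-2-carbaldehyde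
Product: 19 methyl (2E)-2-[(1S)-1,2-bis(triethylsilyloxy)ethyl]-3-{(2R,3S)-3-[(2Z,4S)-4-[(4-methoxyphenyl)methoxy]hexa-2,5-dien-2-yl]oxiran-2-yl}prop-2-enoate, via mesylate 18 (not isolated)
Conditions: LiN(iPr)2, THF, −78 °C (on 3); then 17; then MsCl, −78 → 0 °C; then DBU, 0 °C → rt
Reagents that add atoms: none
Why: Aldol addition of the lithium enolate of 3 to the aldehyde, in-flask mesylation of the aldolate and E1cB elimination with DBU give the thermodynamically preferred 2E enoate (C2 trans to CO2Me), while the C9 and epoxide stereocentres are spectators and the two transient centres are destroyed.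

Step 13
Reactants: 19 methyl (2E)-2-[(1S)-1,2-bis(triethylsilyloxy)ethyl]-3-{(2R,3S)-3-[(2Z,4S)-4-[(4-methoxyphenyl)methoxy]hexa-2,5-dien-2-yl]oxiran-2-yl}prop-2-enoate
Product: 20 methyl (2E)-2-[(1S)-1,2-bis(triethylsilyloxy)ethyl]-3-{(2R,3S)-3-[(2Z,4S)-4-hydroxyhexa-2,5-dien-2-yl]oxiran-2-yl}prop-2-enoate
Conditions: DDQ, CH2Cl2/pH 7 phosphate buffer, 0 °C
Reagents that add atoms: none
Why: Oxidative cleavage of the 4-methoxybenzyl ether at pH 7 frees the C6 hydroxyl without acid, so the silyl ethers and the vinyl epoxide (prone to 5-exo opening by this hydroxyl) survive; 20 is acylated at once.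

Step 14
Reactants: 20 methyl (2E)-2-[(1S)-1,2-bis(triethylsilyloxy)ethyl]-3-{(2R,3S)-3-[(2Z,4S)-4-hydroxyhexa-2,5-dien-2-yl]oxiran-2-yl}prop-2-enoate, 21 2-(bromomethyl)prop-2-enoic acid
Product: 23 (3S,4Z)-5-{(2S,3R)-3-[(1E,3S)-2-(methoxycarbonyl)-3,4-bis(triethylsilyloxy)but-1-en-1-yl]oxiran-2-yl}hexa-1,4-dien-3-yl 2-(bromomethyl)prop-2-enoate, via acid chloride 22 (not isolated)
Conditions: (COCl)2, DMF (cat.), CH2Cl2, 0 °C → rt (on 21); then 20, 2,6-lutidine, CH2Cl2, −20 → 0 °C
Reagents that add atoms: none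
Why: O-acylation of the secondary alcohol by the freshly made acid chloride, with a hindered pyridine base that does not displace the allylic bromide, installs all carbons of the lactone (C11–C13).

Step 15
Reactants: 23 (3S,4Z)-5-{(2S,3R)-3-[(1E,3S)-2-(methoxycarbonyl)-3,4-bis(triethylsilyloxy)but-1-en-1-yl]oxiran-2-yl}hexa-1,4-dien-3-yl 2-(bromomethyl)prop-2-enoate
Product: 24 methyl (2E)-2-[(1S)-1,2-bis(triethylsilyloxy)ethyl]-3-[(2R,3S)-3-{(1Z)-1-[(2R)-4-(bromomethyl)-5-oxo-2,5-dihydrofuran-2-yl]prop-1-en-2-yl}oxiran-2-yl]prop-2-enoate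
Conditions: second-generation Grubbs catalyst RuCl2(=CHPh)(PCy3)(H2IMes) (5 mol%), CH2Cl2 (5 mM), 40 °C
Reagents that add atoms: none
Why: Ring-closing metathesis between the C7 vinyl group and the 1,1-disubstituted acrylate closes the five-membered butenolide far faster than the trisubstituted alkenes can react, giving the 3-(bromomethyl)furanone that carries the latent C7 nucleophile.

Step 16
Reactants: 24 methyl (2E)-2-[(1S)-1,2-bis(triethylsilyloxy)ethyl]-3-[(2R,3S)-3-{(1Z)-1-[(2R)-4-(bromomethyl)-5-oxo-2,5-dihydrofuran-2-yl]prop-1-en-2-yl}oxiran-2-yl]prop-2-enoate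
Product: 25 methyl (2E)-3-[(2R,3S)-3-{(1Z)-1-[(2R)-4-(bromomethyl)-5-oxo-2,5-dihydrofuran-2-yl]prop-1-en-2-yl}oxiran-2-yl]-2-[(1S)-2-oxo-1-(triethylsilyloxy)ethyl]prop-2-enoate
Conditions: (COCl)2, DMSO, CH2Cl2, −78 °C; then iPr2NEt, −78 → −30 °C
Reagents that add atoms: none
Why: Under Swern conditions a primary triethylsilyl ether is cleaved and oxidised directly to the aldehyde while the secondary C9 silyl ether survives, and the non-nucleophilic base spares the allylic bromide and the acidic C6–H of the butenolide.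

Step 17
Reactants: 25 methyl (2E)-3-[(2R,3S)-3-{(1Z)-1-[(2R)-4-(bromomethyl)-5-oxo-2,5-dihydrofuran-2-yl]prop-1-en-2-yl}oxiran-2-yl]-2-[(1S)-2-oxo-1-(triethylsilyloxy)ethyl]prop-2-enoate
Product: 27 methyl (2R,3S,6R,7R,8R,9S)-2,3-epoxy-8-hydroxy-9-(triethylsilyloxy)germacra-1(10)E,4Z,11(13)-trien-12,6-olid-14-oate, via allylchromium dichloride 26 (not isolated)
Conditions: CrCl2 (10 equiv), THF, rt, syringe-pump addition of 25 (final 2 mM)
Reagents that add atoms: none
Why: Proposed new method: divalent chromium inserts into the allylic C13–Br bond to give the butenolide-derived allylchromium dichloride 26, a lactone homoenolate in which C7 (normally the electrophilic β-carbon of the enoate) is nucleophilic, and this adds in SE2′ fashion through a six-membered Zimmerman–Traxler transition state to the C8 aldehyde carbon (also an acceptor), closing the ten-membered ring and regenerating the exocyclic C11=C13 bond; C8 is expected to enter anti to the C6–C5 bond (trans-fused lactone) with C9 equatorial in the chair and Felkin–Anh approach anti to the C9 silyloxy group (7,8-anti and 8,9-anti, hence 8R), the closest known reactions being intermolecular Barbier additions of 3-(bromomethyl)furan-2(5H)-ones to aldehydes and Nozaki–Hiyama macrocyclisations of 2-(bromomethyl)acrylates.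

Step 18
Reactants: 27 methyl (2R,3S,6R,7R,8R,9S)-2,3-epoxy-8-hydroxy-9-(triethylsilyloxy)germacra-1(10)E,4Z,11(13)-trien-12,6-olid-14-oate, 7 (2S,3S)-2,3-dimethyloxirane-2-carboxylic acid
Product: 29 methyl (2R,3S,6R,7S,8S,9S)-8-{[(2S,3S)-2,3-dimethyloxiran-2-yl]carbonyloxy}-2,3-epoxy-9-(triethylsilyloxy)germacra-1(10)E,4Z,11(13)-trien-12,6-olid-14-oate, via alkoxyphosphonium carboxylate 28 (not isolated)
Conditions: PPh3, DIAD, toluene, 0 °C → rt
Reagents that add atoms: none
Why: In this Mitsunobu esterification the C8 alcohol is activated as its alkoxyphosphonium ion and displaced by the carboxylate of 7 in an SN2 step, which installs the epoxyangelate and inverts C8 from R to S in one operation, the non-participating C9 silyl ether excluding neighbouring-group retention.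

Step 19
Reactants: 29 methyl (2R,3S,6R,7S,8S,9S)-8-{[(2S,3S)-2,3-dimethyloxiran-2-yl]carbonyloxy}-2,3-epoxy-9-(triethylsilyloxy)germacra-1(10)E,4Z,11(13)-trien-12,6-olid-14-oate
Product: 31 methyl (2R,3S,6R,7S,8S,9S)-9-acetoxy-8-{[(2S,3S)-2,3-dimethyloxiran-2-yl]carbonyloxy}-2,3-epoxygermacra-1(10)E,4Z,11(13)-trien-12,6-olid-14-oate (CNP0604635.2), via C9 alcohol 30 (not isolated)
Conditions: HF·pyridine, pyridine, THF, 0 °C; then Ac2O, DMAP, pyridine, CH2Cl2, 0 °C (crude 30)
Reagents that add atoms: acetic anhydride (CC(=O)OC(C)=O)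
Why: Buffered HF·pyridine removes the hindered secondary silyl ether without opening either epoxide or causing acyl migration, and immediate DMAP-catalysed acetylation of crude 30 gives the target before the free C9 hydroxyl can attack the neighbouring C2–C3 epoxide.

**Compound list**

1 | dimethyl (2S)-2-hydroxybutanedioate (dimethyl L-malate) | COC(=O)C[C@H](O)C(=O)OC | starting material
2 | methyl (3S)-3,4-dihydroxybutanoate | COC(=O)C[C@H](O)CO | intermediate
3 | methyl (3S)-3,4-bis(triethylsilyloxy)butanoate | COC(=O)C[C@H](O[Si](CC)(CC)CC)CO[Si](CC)(CC)CC | intermediate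
4 | (2Z)-2-methylbut-2-enoic acid (angelic acid) | C/C=C(/C)C(=O)O | starting material
5 | (2Z)-2-methylbut-2-en-1-ol | C/C=C(/C)CO | intermediate
6 | [(2R,3S)-2,3-dimethyloxiran-2-yl]methanol | OC[C@@]1(C)O[C@H]1C | intermediate
7 | (2S,3S)-2,3-dimethyloxirane-2-carboxylic acid | OC(=O)[C@@]1(C)O[C@H]1C | intermediate
8 | prop-2-enal (acrolein) | C=CC=O | starting material
9 | propyne | CC#C | starting material
10 | (3S)-hex-1-en-4-yn-3-ol | O[C@@H](C=C)C#CC | intermediate
11 | sodium (5S)-2,2-bis(2-methoxyethoxy)-3-methyl-5-vinyl-2,5-dihydro-1,2-oxaaluminol-2-uide (cyclic alkenylalanate) | C=C[C@H]1C=C(C)[Al-](OCCOC)(OCCOC)O1.[Na+] | intermediate (not isolated)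
12 | (3S,4Z)-5-iodohexa-1,4-dien-3-ol | O[C@@H](C=C)/C=C(/C)I | intermediate
13 | 1-({[(3S,4Z)-5-iodohexa-1,4-dien-3-yl]oxy}methyl)-4-methoxybenzene | COc1ccc(CO[C@@H](C=C)/C=C(/C)I)cc1 | intermediate
14 | (2Z)-3-(tributylstannyl)prop-2-en-1-ol | CCCC[Sn](CCCC)(CCCC)/C=C\CO | starting material
15 | (2Z,4Z,6S)-6-[(4-methoxyphenyl)methoxy]-4-methylocta-2,4,7-trien-1-ol | COc1ccc(CO[C@@H](C=C)/C=C(/C)\C=C/CO)cc1 | intermediate
16 | {(2R,3S)-3-[(2Z,4S)-4-[(4-methoxyphenyl)methoxy]hexa-2,5-dien-2-yl]oxiran-2-yl}methanol | COc1ccc(CO[C@@H](C=C)/C=C(/C)[C@@H]2O[C@@H]2CO)cc1 | intermediate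
17 | (2S,3S)-3-[(2Z,4S)-4-[(4-methoxyphenyl)methoxy]hexa-2,5-dien-2-yl]oxirane-2-carbaldehyde | COc1ccc(CO[C@@H](C=C)/C=C(/C)[C@@H]2O[C@@H]2C=O)cc1 | intermediate
18 | methyl 2-[(1S)-1,2-bis(triethylsilyloxy)ethyl]-3-(methylsulfonyloxy)-3-{cis-3-[(2Z,4S)-4-[(4-methoxyphenyl)methoxy]hexa-2,5-dien-2-yl]oxiran-2-yl}propanoate, oxirane configured as in 17, both epimers at the two propanoate carbons (left undefined, lost on elimination) | COc1ccc(CO[C@@H](C=C)/C=C(/C)[C@@H]2O[C@@H]2C(OS(C)(=O)=O)C(C(=O)OC)[C@H](O[Si](CC)(CC)CC)CO[Si](CC)(CC)CC)cc1 | intermediate (not isolated)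
19 | methyl (2E)-2-[(1S)-1,2-bis(triethylsilyloxy)ethyl]-3-{(2R,3S)-3-[(2Z,4S)-4-[(4-methoxyphenyl)methoxy]hexa-2,5-dien-2-yl]oxiran-2-yl}prop-2-enoate | COc1ccc(CO[C@@H](C=C)/C=C(/C)[C@@H]2O[C@@H]2/C=C(/C(=O)OC)[C@H](O[Si](CC)(CC)CC)CO[Si](CC)(CC)CC)cc1 | intermediate
20 | methyl (2E)-2-[(1S)-1,2-bis(triethylsilyloxy)ethyl]-3-{(2R,3S)-3-[(2Z,4S)-4-hydroxyhexa-2,5-dien-2-yl]oxiran-2-yl}prop-2-enoate | O[C@@H](C=C)/C=C(/C)[C@@H]1O[C@@H]1/C=C(/C(=O)OC)[C@H](O[Si](CC)(CC)CC)CO[Si](CC)(CC)CC | intermediate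
21 | 2-(bromomethyl)prop-2-enoic acid | C=C(CBr)C(=O)O | starting material
22 | 2-(bromomethyl)prop-2-enoyl chloride | C=C(CBr)C(Cl)=O | intermediate (not isolated)
23 | (3S,4Z)-5-{(2S,3R)-3-[(1E,3S)-2-(methoxycarbonyl)-3,4-bis(triethylsilyloxy)but-1-en-1-yl]oxiran-2-yl}hexa-1,4-dien-3-yl 2-(bromomethyl)prop-2-enoate | C=C(CBr)C(=O)O[C@@H](C=C)/C=C(/C)[C@@H]1O[C@@H]1/C=C(/C(=O)OC)[C@H](O[Si](CC)(CC)CC)CO[Si](CC)(CC)CC | intermediate
24 | methyl (2E)-2-[(1S)-1,2-bis(triethylsilyloxy)ethyl]-3-[(2R,3S)-3-{(1Z)-1-[(2R)-4-(bromomethyl)-5-oxo-2,5-dihydrofuran-2-yl]prop-1-en-2-yl}oxiran-2-yl]prop-2-enoate | O=C1O[C@@H](C=C1CBr)/C=C(/C)[C@@H]2O[C@@H]2/C=C(/C(=O)OC)[C@H](O[Si](CC)(CC)CC)CO[Si](CC)(CC)CC | intermediate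
25 | methyl (2E)-3-[(2R,3S)-3-{(1Z)-1-[(2R)-4-(bromomethyl)-5-oxo-2,5-dihydrofuran-2-yl]prop-1-en-2-yl}oxiran-2-yl]-2-[(1S)-2-oxo-1-(triethylsilyloxy)ethyl]prop-2-enoate | O=C1O[C@@H](C=C1CBr)/C=C(/C)[C@@H]2O[C@@H]2/C=C(/C(=O)OC)[C@H](O[Si](CC)(CC)CC)C=O | intermediate
26 | allylchromium dichloride of 25 (CrCl2 in place of Br on the furanone CH2; all stereocentres as in 25) | O=C1O[C@@H](C=C1C[Cr](Cl)Cl)/C=C(/C)[C@@H]2O[C@@H]2/C=C(/C(=O)OC)[C@H](O[Si](CC)(CC)CC)C=O | intermediate (not isolated)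
27 | methyl (2R,3S,6R,7R,8R,9S)-2,3-epoxy-8-hydroxy-9-(triethylsilyloxy)germacra-1(10)E,4Z,11(13)-trien-12,6-olid-14-oate | C=C1C(=O)O[C@@H]2/C=C(/C)[C@@H]3O[C@@H]3/C=C(/C(=O)OC)[C@H](O[Si](CC)(CC)CC)[C@H](O)[C@@H]12 | intermediate
28 | (8R)-8-O-triphenylphosphonio derivative of 27 as its (2S,3S)-2,3-dimethyloxirane-2-carboxylate ion pair | C=C1C(=O)O[C@@H]2/C=C(/C)[C@@H]3O[C@@H]3/C=C(/C(=O)OC)[C@H](O[Si](CC)(CC)CC)[C@H](O[P+](c4ccccc4)(c4ccccc4)c4ccccc4)[C@@H]12.[O-]C(=O)[C@@]1(C)O[C@H]1C | intermediate (not isolated)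
29 | methyl (2R,3S,6R,7S,8S,9S)-8-{[(2S,3S)-2,3-dimethyloxiran-2-yl]carbonyloxy}-2,3-epoxy-9-(triethylsilyloxy)germacra-1(10)E,4Z,11(13)-trien-12,6-olid-14-oate | C=C1C(=O)O[C@@H]2/C=C(/C)[C@@H]3O[C@@H]3/C=C(/C(=O)OC)[C@H](O[Si](CC)(CC)CC)[C@@H](OC(=O)[C@@]3(C)O[C@H]3C)[C@@H]12 | intermediate
30 | methyl (2R,3S,6R,7S,8S,9S)-8-{[(2S,3S)-2,3-dimethyloxiran-2-yl]carbonyloxy}-2,3-epoxy-9-hydroxygermacra-1(10)E,4Z,11(13)-trien-12,6-olid-14-oate | C=C1C(=O)O[C@@H]2/C=C(/C)[C@@H]3O[C@@H]3/C=C(/C(=O)OC)[C@H](O)[C@@H](OC(=O)[C@@]3(C)O[C@H]3C)[C@@H]12 | intermediate (not isolated)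
31 | methyl (2R,3S,6R,7S,8S,9S)-9-acetoxy-8-{[(2S,3S)-2,3-dimethyloxiran-2-yl]carbonyloxy}-2,3-epoxygermacra-1(10)E,4Z,11(13)-trien-12,6-olid-14-oate (CNP0604635.2) | C=C1C(=O)O[C@@H]2/C=C(/C)[C@@H]3O[C@@H]3/C=C(/C(=O)OC)[C@H](OC(C)=O)[C@@H](OC(=O)[C@@]3(C)O[C@H]3C)[C@@H]12 | target

**Step count and risks**

Total step count: 19 (steps 1–2 to ester 3, steps 3–5 to acid 7, steps 6–19 main line).
Longest linear sequence: 14 steps (8 and 9 to 31, steps 6–19).

The three steps most likely to fail: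

Step 17 (chromium macrocyclisation). The ten-membered ring may not close (oligomers), or ring strain may override the chair/Felkin preference and give the cis-fused lactone or the 8S epimer. The fallback sets out from 25 and comes back at 29. At high dilution in dioxane a thiazolium-derived carbene (3-benzyl-5-(2-hydroxyethyl)-4-methylthiazolium chloride, iPr2NEt) turns the C8 aldehyde into an acyl-anion equivalent, which adds to C7 of the bromomethyl butenolide and expels bromide (Stetter-type SN2′ closure). This gives the macrocyclic ketone methyl (2R,3S,6R,7S,9S)-2,3-epoxy-8-oxo-9-(triethylsilyloxy)germacra-1(10)E,4Z,11(13)-trien-12,6-olid-14-oate F1. Reduction with NaBH4/CeCl3·7H2O at −78 °C, under Felkin–Anh control by the non-chelating C9 silyl ether, gives the 8S alcohol methyl (2R,3S,6R,7R,8S,9S)-2,3-epoxy-8-hydroxy-9-(triethylsilyloxy)germacra-1(10)E,4Z,11(13)-trien-12,6-olid-14-oate F2. F2 is also what is in hand if the chromium reaction itself delivers the 8S epimer. Yamaguchi esterification of F2 with 7 (2,4,6-trichlorobenzoyl chloride, Et3N, DMAP, toluene) then gives 29 with retention.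

Step 18 (Mitsunobu inversion at a hindered ring carbinol). Elimination or no reaction is possible. The fallback sets out from 27 and comes back at 29. Compound 27 is converted with ClCH2SO2Cl and pyridine into the chloromethanesulfonate methyl (2R,3S,6R,7S,8R,9S)-8-[(chloromethyl)sulfonyloxy]-2,3-epoxy-9-(triethylsilyloxy)germacra-1(10)E,4Z,11(13)-trien-12,6-olid-14-oate F3. This isolable sulfonate is displaced with inversion by the caesium salt of 7 (Cs2CO3, 18-crown-6, toluene, 50 °C) to give 29.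

Step 12 (aldol–mesylation–elimination on the base-sensitive cis-epoxy aldehyde). Epimerisation, Payne rearrangement of the aldolate or E/Z mixtures are possible.

**Further compounds**

F1 | step 17 | methyl (2R,3S,6R,7S,9S)-2,3-epoxy-8-oxo-9-(triethylsilyloxy)germacra-1(10)E,4Z,11(13)-trien-12,6-olid-14-oate | C=C1C(=O)O[C@@H]2/C=C(/C)[C@@H]3O[C@@H]3/C=C(/C(=O)OC)[C@H](O[Si](CC)(CC)CC)C(=O)[C@@H]12
F2 | step 17 | methyl (2R,3S,6R,7R,8S,9S)-2,3-epoxy-8-hydroxy-9-(triethylsilyloxy)germacra-1(10)E,4Z,11(13)-trien-12,6-olid-14-oate | C=C1C(=O)O[C@@H]2/C=C(/C)[C@@H]3O[C@@H]3/C=C(/C(=O)OC)[C@H](O[Si](CC)(CC)CC)[C@@H](O)[C@@H]12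
F3 | step 18 | methyl (2R,3S,6R,7S,8R,9S)-8-[(chloromethyl)sulfonyloxy]-2,3-epoxy-9-(triethylsilyloxy)germacra-1(10)E,4Z,11(13)-trien-12,6-olid-14-oate | C=C1C(=O)O[C@@H]2/C=C(/C)[C@@H]3O[C@@H]3/C=C(/C(=O)OC)[C@H](O[Si](CC)(CC)CC)[C@H](OS(=O)(=O)CCl)[C@@H]12
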